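**Plan**

1. Retrosynthesis: the three O-benzyl groups and the 5-O-methyl group are removed first. Ring A is then cut at C4a–C5 and traced back to a cyclobutenone, the cyclobutenone–pyranone bond (future C8–C8a) is cut next, and the pyranone is opened at O1–C2 and at the aroyl C–C bond.
2. Enabling feature: ring A carries oxygen at C5 and C8 (para to each other), a third oxygen at C7 next to C8, and hydrogen at C6. This is the hydroquinone monoether pattern that a 3-alkoxy-4-methoxy-4-alkenylcyclobutenone gives when it expands across the alkenyl double bond, here the C4a=C8a bond of a 4-pyranone that already is ring C.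
3. Forward: the ring B acid chloride and 4-methoxybutenone give the 2-aryl-4-pyranone (ring C), and squaric acid gives benzyl semisquarate. The C6-lithiated pyranone adds to the semisquarate, the carbinol is methylated, and thermolysis closes ring A last.
4. Methylation of the chelated 5-hydroxyl and one hydrogenolysis of three benzyl ethers finish the synthesis.
5. Stereochemistry: the target is achiral. The only stereocentres on the way (the carbinol carbon of the cyclobutenones, C4a of a transient dienone) are racemic and vanish on aromatisation. The one stereochemical demand is outward rotation of the methoxy group in the ring opening.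

Key step: step 10

Remark: compound 7 is drawn as the diketone although it should exist largely as an enol; compounds 11, 14, 15 and 17 are racemic and no enantiocontrol is needed.

**Route**

Step 1
Reactants: 1 methyl 3,5-dihydroxy-4-methoxybenzoate
Product: 2 methyl 3,5-bis(benzyloxy)-4-methoxybenzoate
Conditions: BnBr, K2CO3, DMF, 60 °C
Reagents that add atoms: benzyl bromide, BrCc1ccccc1
Why: Williamson etherification of both phenols under carbonate base leaves the methyl ester untouched.

Step 2
Reactants: 2 methyl 3,5-bis(benzyloxy)-4-methoxybenzoate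
Product: 3 3,5-bis(benzyloxy)-4-methoxybenzoic acid
Conditions: LiOH, THF/MeOH/H2O, 50 °C; then aq. HCl
Reagents that add atoms: lithium hydroxide, [Li+].[OH-]
Why: Ester saponification spares the aryl benzyl and methyl ethers and gives the acid on acidification.

Step 3
Reactants: 3 3,5-bis(benzyloxy)-4-methoxybenzoic acid
Product: 4 3,5-bis(benzyloxy)-4-methoxybenzoyl chloride
Conditions: (COCl)2, cat. DMF, CH2Cl2, 0 °C to rt
Reagents that add atoms: oxalyl chloride, ClC(=O)C(Cl)=O
Why: Acid chloride formation through the catalytic chloroiminium (Vilsmeier-type) species runs cold and without strong acid, so the benzyl ethers should survive.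

Step 4
Reactants: 4 3,5-bis(benzyloxy)-4-methoxybenzoyl chloride; 5 (E)-4-methoxybut-3-en-2-one
Product: 7 (E)-1-[3,5-bis(benzyloxy)-4-methoxyphenyl]-5-methoxypent-4-ene-1,3-dione, via lithium dienolate 6 (not isolated)
Conditions: 5 (2.1 equiv), LiN(SiMe3)2 (2.1 equiv), THF, −78 °C; then 4, −78 °C; aq. NH4Cl
Reagents that add atoms: none
Why: Kinetic deprotonation of the methyl ketone gives the cross-conjugated lithium dienolate, which undergoes Claisen-type C-acylation by the acid chloride at low temperature, the second equivalent of enolate taking up the acidic proton of the new 1,3-diketone.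

Step 5
Reactants: 7 (E)-1-[3,5-bis(benzyloxy)-4-methoxyphenyl]-5-methoxypent-4-ene-1,3-dione
Product: 8 2-[3,5-bis(benzyloxy)-4-methoxyphenyl]-4H-pyran-4-one
Conditions: CF3CO2H (cat.), toluene, rt
Reagents that add atoms: none
Why: Acid-catalysed 6-endo oxa-Michael addition of the diketone enol oxygen to the β-methoxy enone followed by loss of methanol (addition–elimination) is the standard closure to 2-substituted 4-pyranones.

Step 6
Reactants: 9 squaric acid
Product: 10 3,4-bis(benzyloxy)cyclobut-3-ene-1,2-dione (dibenzyl squarate)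
Conditions: BnOH (excess), toluene, reflux, Dean–Stark trap
Reagents that add atoms: benzyl alcohol, OCc1ccccc1
Why: Squaric acid is a vinylogous carboxylic acid and is esterified by alcohols under azeotropic removal of water (Fischer-type esterification).

Step 7
Reactants: 10 3,4-bis(benzyloxy)cyclobut-3-ene-1,2-dione
Product: 12 3-(benzyloxy)cyclobut-3-ene-1,2-dione (benzyl semisquarate), via hydroxycyclobutenone 11 (not isolated)
Conditions: LiAlH(OtBu)3, THF, −78 to −20 °C; aq. HCl quench; then conc. aq. HCl (cat.), CH2Cl2, rt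
Reagents that add atoms: water, O
Why: The bulky hydride reduces one squarate carbonyl in a 1,2-manner, and acid then ionises the carbinol to an alkoxy-stabilised cyclobutenyl cation that is rehydrated at the distal benzyloxy-bearing carbon and expels benzyl alcohol (1,3-transposition), the established reduction–hydrolysis route from dialkyl squarates to alkyl semisquarates.

Step 8
Reactants: 8 2-[3,5-bis(benzyloxy)-4-methoxyphenyl]-4H-pyran-4-one; 12 3-(benzyloxy)cyclobut-3-ene-1,2-dione
Product: 14 racemic 3-(benzyloxy)-4-{6-[3,5-bis(benzyloxy)-4-methoxyphenyl]-4-oxo-4H-pyran-2-yl}-4-hydroxycyclobut-2-en-1-one, via 6-lithiopyranone 13 (not isolated)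
Conditions: lithium 2,2,6,6-tetramethylpiperidide (from 2,2,6,6-tetramethylpiperidine and n-BuLi), THF, −78 °C, slow inverse addition of 8; then transfer onto 12, THF, −78 °C; aq. NH4Cl at −78 °C
Reagents that add atoms: none
Why: Deprotonative lithiation by a hindered amide at the carbon next to the ring oxygen is the established metalation site of chromones and 4-pyranones that are unsubstituted there, and organolithiums add 1,2 to the ketone-like carbonyl of an alkoxycyclobutenedione (the one flanking the alkoxy-bearing carbon, the other being a vinylogous ester), which places the benzyloxy group next to the new, racemic carbinol carbon.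

Step 9
Reactants: 14 racemic 3-(benzyloxy)-4-{6-[3,5-bis(benzyloxy)-4-methoxyphenyl]-4-oxo-4H-pyran-2-yl}-4-hydroxycyclobut-2-en-1-one
Product: 15 racemic 3-(benzyloxy)-4-{6-[3,5-bis(benzyloxy)-4-methoxyphenyl]-4-oxo-4H-pyran-2-yl}-4-methoxycyclobut-2-en-1-one
Conditions: MeI, Ag2O, 4 Å molecular sieves, MeCN, rt, dark
Reagents that add atoms: iodomethane, CI
Why: Purdie methylation with iodomethane and Ag2O etherifies the tertiary cyclobutenol under nearly neutral conditions that are customary for 4-hydroxycyclobutenones and should avoid base-induced ring cleavage.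

Step 10
Reactants: 15 racemic 3-(benzyloxy)-4-{6-[3,5-bis(benzyloxy)-4-methoxyphenyl]-4-oxo-4H-pyran-2-yl}-4-methoxycyclobut-2-en-1-one
Product: 18 7-(benzyloxy)-2-[3,5-bis(benzyloxy)-4-methoxyphenyl]-5-hydroxy-8-methoxy-4H-chromen-4-one, via dienylketene 16 (not isolated), via 4aH-chromenedione 17 (not isolated)
Conditions: degassed p-xylene (dilute), reflux (138 °C), argon
Reagents that add atoms: none
Why: Proposed new method: heating should trigger conrotatory 4π electrocyclic opening of the cyclobutenone C1–C4 bond, and because the donor methoxy group at C4 rotates outward the pyranonyl arm ends up cis to the ketene in dienylketene 16. The electrophilic ketene carbon then bonds to pyranone C5, the nucleophilic α-carbon of the vinylogous ester, in a thermal disrotatory 6π electrocyclisation that closes the six-membered carbocycle ring A by forming the C4a–C5 bond, and enolisation of the doubly activated C4a–H of dienone 17 gives the chelated 5-phenol. The closest known reaction type is the Moore ring expansion of 4-aryl-, 4-heteroaryl- and 4-alkenyl-4-alkoxycyclobutenones to hydroquinone monoethers; a 4-pyranon-2-yl arm has not been used in it. No stereocentre survives, since the quaternary carbon of 15 becomes C8 of the arene and the transient C4a centre of 17 is lost on tautomerisation. The step needs torquoselectivity, secured by the C4 methoxy group, and a single closure site, secured because pyranone C6 has only one carbon neighbour (C5, the other being the ring oxygen); the pattern 5-OH, 6-H, 7-OBn, 8-OMe is already fixed in 15 by the regiochemistry of step 8.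

Step 11
Reactants: 18 7-(benzyloxy)-2-[3,5-bis(benzyloxy)-4-methoxyphenyl]-5-hydroxy-8-methoxy-4H-chromen-4-one
Product: 19 7-(benzyloxy)-2-[3,5-bis(benzyloxy)-4-methoxyphenyl]-5,8-dimethoxy-4H-chromen-4-one
Conditions: Me2SO4, K2CO3, acetone, reflux
Reagents that add atoms: dimethyl sulfate, COS(=O)(=O)OC
Why: Forcing Williamson methylation with dimethyl sulfate and K2CO3 in hot acetone is the usual way to alkylate the hydrogen-bonded 5-hydroxyl of a flavone, and no other free hydroxyl is present.

Step 12
Reactants: 19 7-(benzyloxy)-2-[3,5-bis(benzyloxy)-4-methoxyphenyl]-5,8-dimethoxy-4H-chromen-4-one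
Product: 20 2-(3,5-dihydroxy-4-methoxyphenyl)-7-hydroxy-5,8-dimethoxy-4H-chromen-4-one (CNP0218554.0)
Conditions: H2 (1 atm), 10% Pd/C, EtOAc/MeOH, rt
Reagents that add atoms: none
Why: Catalytic hydrogenolysis over Pd/C cleaves the three aryl benzyl ethers, while the methyl ethers and the chromone double bond (part of a vinylogous ester) should be untouched at one atmosphere of hydrogen.

**Compound list**

1 | methyl 3,5-dihydroxy-4-methoxybenzoate | COC(=O)c1cc(O)c(OC)c(O)c1 | starting material
2 | methyl 3,5-bis(benzyloxy)-4-methoxybenzoate | COC(=O)c1cc(OCc2ccccc2)c(OC)c(OCc2ccccc2)c1 | intermediate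
3 | 3,5-bis(benzyloxy)-4-methoxybenzoic acid | COc1c(OCc2ccccc2)cc(C(=O)O)cc1OCc1ccccc1 | intermediate
4 | 3,5-bis(benzyloxy)-4-methoxybenzoyl chloride | COc1c(OCc2ccccc2)cc(C(Cl)=O)cc1OCc1ccccc1 | intermediate
5 | (E)-4-methoxybut-3-en-2-one | CO/C=C/C(C)=O | starting material
6 | lithium (E)-4-methoxybuta-1,3-dien-2-olate | [Li+].[O-]C(=C)/C=C/OC | intermediate (not isolated)
7 | (E)-1-[3,5-bis(benzyloxy)-4-methoxyphenyl]-5-methoxypent-4-ene-1,3-dione | CO/C=C/C(=O)CC(=O)c1cc(OCc2ccccc2)c(OC)c(OCc2ccccc2)c1 | intermediate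
8 | 2-[3,5-bis(benzyloxy)-4-methoxyphenyl]-4H-pyran-4-one | COc1c(OCc2ccccc2)cc(-c2cc(=O)cco2)cc1OCc1ccccc1 | intermediate
9 | squaric acid (3,4-dihydroxycyclobut-3-ene-1,2-dione) | OC1=C(O)C(=O)C1=O | starting material
10 | 3,4-bis(benzyloxy)cyclobut-3-ene-1,2-dione | O=C1C(=O)C(OCc2ccccc2)=C1OCc1ccccc1 | intermediate
11 | racemic 2,3-bis(benzyloxy)-4-hydroxycyclobut-2-en-1-one | O=C1C(OCc2ccccc2)=C(OCc2ccccc2)C1O | intermediate (not isolated)
12 | 3-(benzyloxy)cyclobut-3-ene-1,2-dione | O=C1C=C(OCc2ccccc2)C1=O | intermediate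
13 | {6-[3,5-bis(benzyloxy)-4-methoxyphenyl]-4-oxo-4H-pyran-2-yl}lithium | [Li]c1cc(=O)cc(-c2cc(OCc3ccccc3)c(OC)c(OCc3ccccc3)c2)o1 | intermediate (not isolated)
14 | racemic 3-(benzyloxy)-4-{6-[3,5-bis(benzyloxy)-4-methoxyphenyl]-4-oxo-4H-pyran-2-yl}-4-hydroxycyclobut-2-en-1-one | OC1(c2cc(=O)cc(-c3cc(OCc4ccccc4)c(OC)c(OCc4ccccc4)c3)o2)C(OCc2ccccc2)=CC1=O | intermediate
15 | racemic 3-(benzyloxy)-4-{6-[3,5-bis(benzyloxy)-4-methoxyphenyl]-4-oxo-4H-pyran-2-yl}-4-methoxycyclobut-2-en-1-one | COC1(c2cc(=O)cc(-c3cc(OCc4ccccc4)c(OC)c(OCc4ccccc4)c3)o2)C(OCc2ccccc2)=CC1=O | intermediate (key-step precursor)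
16 | (3Z)-3-(benzyloxy)-4-{6-[3,5-bis(benzyloxy)-4-methoxyphenyl]-4-oxo-4H-pyran-2-yl}-4-methoxybuta-1,3-dien-1-one | O=C=C/C(OCc1ccccc1)=C(/OC)c1cc(=O)cc(-c2cc(OCc3ccccc3)c(OC)c(OCc3ccccc3)c2)o1 | intermediate (not isolated)
17 | racemic 7-(benzyloxy)-2-[3,5-bis(benzyloxy)-4-methoxyphenyl]-8-methoxy-4H-chromene-4,5(4aH)-dione | COC1=C2OC(c3cc(OCc4ccccc4)c(OC)c(OCc4ccccc4)c3)=CC(=O)C2C(=O)C=C1OCc1ccccc1 | intermediate (not isolated)
18 | 7-(benzyloxy)-2-[3,5-bis(benzyloxy)-4-methoxyphenyl]-5-hydroxy-8-methoxy-4H-chromen-4-one | COc1c(OCc2ccccc2)cc(O)c2c(=O)cc(-c3cc(OCc4ccccc4)c(OC)c(OCc4ccccc4)c3)oc12 | intermediate (key-step product)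
19 | 7-(benzyloxy)-2-[3,5-bis(benzyloxy)-4-methoxyphenyl]-5,8-dimethoxy-4H-chromen-4-one | COc1cc(OCc2ccccc2)c(OC)c2oc(-c3cc(OCc4ccccc4)c(OC)c(OCc4ccccc4)c3)cc(=O)c12 | intermediate
20 | 2-(3,5-dihydroxy-4-methoxyphenyl)-7-hydroxy-5,8-dimethoxy-4H-chromen-4-one | COc1c(O)cc(-c2cc(=O)c3c(OC)cc(O)c(OC)c3o2)cc1O | target

**Step count**

Total: 12 steps. Longest linear sequence: 10 steps (steps 1 to 5, then 8 to 12); steps 6 and 7 form the two-step squarate branch.

**Steps most likely to fail**

1. Step 10 (Proposed new method). The pyranone C5=C6 bond may be reluctant to enter the 6π closure because this interrupts the pyranone conjugation. The ketene would then live long enough to dimerise or to be captured by adventitious nucleophiles, and inward rotation of the methoxy group would give a ketene that cannot cyclise.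
Fallback by known chemistry, setting out from 4 and returning at 19. Commercial 1-(2,4,6-trihydroxyphenyl)ethan-1-one is converted with LiN(SiMe3)2 (THF, −78 °C) into tetralithium 2-(1-oxidoethenyl)benzene-1,3,5-triolate F1, which is C-aroylated by 4 to give 1-[3,5-bis(benzyloxy)-4-methoxyphenyl]-3-(2,4,6-trihydroxyphenyl)propane-1,3-dione F2. Acid cyclodehydration (AcOH, cat. H2SO4, 60 °C) should close the chromone to 2-[3,5-bis(benzyloxy)-4-methoxyphenyl]-5,7-dihydroxy-4H-chromen-4-one F3. The non-chelated 7-hydroxyl is benzylated selectively (BnBr, K2CO3, acetone) to 7-(benzyloxy)-2-[3,5-bis(benzyloxy)-4-methoxyphenyl]-5-hydroxy-4H-chromen-4-one F4. Elbs persulfate oxidation (K2S2O8, aq. KOH, pyridine, rt) introduces oxygen para to the 5-hydroxyl as potassium 7-(benzyloxy)-2-[3,5-bis(benzyloxy)-4-methoxyphenyl]-5-hydroxy-4-oxo-4H-chromen-8-yl sulfate F5, which warm dilute HCl with Na2SO3 hydrolyses to 7-(benzyloxy)-2-[3,5-bis(benzyloxy)-4-methoxyphenyl]-5,8-dihydroxy-4H-chromen-4-one F6. Methylation of both hydroxyls (Me2SO4, K2CO3, acetone, reflux) then gives 19.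

2. Step 8. Deprotonation may compete at C3 or C5 of the pyranone, the lithiated pyranone may add to not yet metalated pyranone, or it may decompose by ring opening before it reaches the semisquarate.
Fallback, setting out from 8 and returning at 14. Zincation of 8 with TMPZnCl·LiCl (THF, 25 °C) gives {6-[3,5-bis(benzyloxy)-4-methoxyphenyl]-4-oxo-4H-pyran-2-yl}zinc chloride F7, which is quenched with I2 to 2-[3,5-bis(benzyloxy)-4-methoxyphenyl]-6-iodo-4H-pyran-4-one F8. This is an isolable compound whose regiochemistry can be checked before use. Iodine–magnesium exchange (i-PrMgCl·LiCl, THF, −40 °C) then gives {6-[3,5-bis(benzyloxy)-4-methoxyphenyl]-4-oxo-4H-pyran-2-yl}magnesium chloride F9, which is added to 12 at −40 °C to deliver 14.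

3. Step 9. The strained tertiary cyclobutenol may fragment (retro-aldol-type ring cleavage) or the pyranone carbonyl oxygen may be methylated in competition with the hindered hydroxyl.
Fallback, setting out from 14 and returning at 19. The free carbinol 14 is heated as in step 10, since 4-hydroxycyclobutenones undergo the same ring expansion, and a Na2S2O4 wash returns any quinone formed by air oxidation. The resulting 7-(benzyloxy)-2-[3,5-bis(benzyloxy)-4-methoxyphenyl]-5,8-dihydroxy-4H-chromen-4-one F10 (the same hydroquinone as F6) is methylated at both hydroxyls with Me2SO4 and K2CO3 in refluxing acetone. This gives 19 directly and makes step 11 unnecessary.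

**Further compounds**

F1 | step 10 | tetralithium 2-(1-oxidoethenyl)benzene-1,3,5-triolate | [Li+].[Li+].[Li+].[Li+].C=C([O-])c1c([O-])cc([O-])cc1[O-]
F2 | step 10 | 1-[3,5-bis(benzyloxy)-4-methoxyphenyl]-3-(2,4,6-trihydroxyphenyl)propane-1,3-dione | COc1c(OCc2ccccc2)cc(C(=O)CC(=O)c2c(O)cc(O)cc2O)cc1OCc1ccccc1
F3 | step 10 | 2-[3,5-bis(benzyloxy)-4-methoxyphenyl]-5,7-dihydroxy-4H-chromen-4-one | COc1c(OCc2ccccc2)cc(-c2cc(=O)c3c(O)cc(O)cc3o2)cc1OCc1ccccc1
F4 | step 10 | 7-(benzyloxy)-2-[3,5-bis(benzyloxy)-4-methoxyphenyl]-5-hydroxy-4H-chromen-4-one | COc1c(OCc2ccccc2)cc(-c2cc(=O)c3c(O)cc(OCc4ccccc4)cc3o2)cc1OCc1ccccc1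
F5 | step 10 | potassium 7-(benzyloxy)-2-[3,5-bis(benzyloxy)-4-methoxyphenyl]-5-hydroxy-4-oxo-4H-chromen-8-yl sulfate | [K+].COc1c(OCc2ccccc2)cc(-c2cc(=O)c3c(O)cc(OCc4ccccc4)c(OS(=O)(=O)[O-])c3o2)cc1OCc1ccccc1
F6 | step 10 | 7-(benzyloxy)-2-[3,5-bis(benzyloxy)-4-methoxyphenyl]-5,8-dihydroxy-4H-chromen-4-one | COc1c(OCc2ccccc2)cc(-c2cc(=O)c3c(O)cc(OCc4ccccc4)c(O)c3o2)cc1OCc1ccccc1
F7 | step 8 | {6-[3,5-bis(benzyloxy)-4-methoxyphenyl]-4-oxo-4H-pyran-2-yl}zinc chloride | COc1c(OCc2ccccc2)cc(-c2cc(=O)cc([Zn]Cl)o2)cc1OCc1ccccc1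
F8 | step 8 | 2-[3,5-bis(benzyloxy)-4-methoxyphenyl]-6-iodo-4H-pyran-4-one | COc1c(OCc2ccccc2)cc(-c2cc(=O)cc(I)o2)cc1OCc1ccccc1
F9 | step 8 | {6-[3,5-bis(benzyloxy)-4-methoxyphenyl]-4-oxo-4H-pyran-2-yl}magnesium chloride | COc1c(OCc2ccccc2)cc(-c2cc(=O)cc([Mg]Cl)o2)cc1OCc1ccccc1
F10 | step 9 | 7-(benzyloxy)-2-[3,5-bis(benzyloxy)-4-methoxyphenyl]-5,8-dihydroxy-4H-chromen-4-one | COc1c(OCc2ccccc2)cc(-c2cc(=O)c3c(O)cc(OCc4ccccc4)c(O)c3o2)cc1OCc1ccccc1
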